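**Assumptions.**
- Pyran numbering throughout: O1, C2 (CH3), C3 (CH2OH), C4 (CH2CO2R), C5 (CO2Me), C6.
- Dienol 8 is drawn as its hydrogen-bonded (Z)-enol; it equilibrates with its formyl tautomers.
- Iodide 3 and alcohol 5 are believed to be catalogue compounds (not checked); their one-step preparations are included so that the route starts from bulk chemicals.

## The problem

The target 13 is a 3,4-dihydro-2H-pyran carrying a methyl group on C2, a hydroxymethyl group on C3, an acetic acid arm on C4 (esterified with hydroxytyrosol) and a methyl ester on C5. C2, C3 and C4 are contiguous stereocentres (2R,3R,4S), and each substituent is trans to its ring neighbour. The unsaturated half of the ring, O1–C6H=C5–CO2Me, is a vinylogous carbonate, but C2 bears carbon and hydrogen, not a second oxygen, so the ring is not the acetal that enol-ether hetero-Diels–Alder or lactol chemistry delivers. C4 is β to two ester carbonyl groups (the one on C5 and the one in the arm); it is the centre of a 3-substituted glutarate whose two termini must be told apart. Only C4 is configurationally fixed under all conditions: at the aldehyde oxidation level C3 is α to a formyl group and O1–C2 is the bond of a β-alkoxy aldehyde, so C3 can epimerise and C2 can be reset by retro-oxa-Michael/oxa-Michael reaction, and C4 can therefore control the other two. The sensitive points are the primary alcohol (it can close a δ-lactone onto the arm ester and expel hydroxytyrosol), the catechol (oxidation), the β-alkoxy aldehyde precursor (β-elimination) and the enol ether (acid).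

The feature that the plan exploits: O1–C6=C5 is the enol of a 2-formyl ester, and the next ring atom, C4, is also the β-carbon of the arm ester C4–CH2–C(=O)O. O1, C6, C5, C4 and both ester groups therefore belong to one achiral, fully conjugated dienol (nucleophilic at O1, electrophilic at C4). The two remaining ring atoms, C2 and C3, with the methyl group and the one-carbon substituent, are the C=C bond of (E)-crotonaldehyde.

## Retrosynthesis

**13 ⇒ 12.** The two ArO–CH2Ph bonds are cut last. Benzyl ethers are preferred to silyl ethers or a ketal because they leave with hydrogen on palladium without acid, base or fluoride, any of which could drive the C3 hydroxymethyl group onto the arm ester. The skeleton of 12 is no simpler; the forward step must spare the C5=C6 bond, a deactivated trisubstituted alkene.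

**12 ⇒ 11.** No bond is cut; C3–CH2OH is traced back to C3–CHO. A C3 ester would have to be reduced beside two other esters, whereas the aldehyde is reduced selectively, is the oxidation level a simple enal brings, and makes C3 and C2 correctable. The forward reduction must outrun β-elimination of the ring oxygen and be quenched before the new alkoxide lactonises.

**11 ⇒ 8 + 9 (key disconnection).** Two ring bonds are cut, O1–C2 and C3–C4, with the oxa-Michael adduct 10 as the intermediate between them. The neighbouring pair O1–C6/C4–C5 (hetero-Diels–Alder sense) would need an enol ether and put oxygen on C2. Cutting O1–C2 alone leaves C3–C4 and the stereocentre C4 to a separate step. Cutting the arm ester first leaves the ring problem untouched. The chosen pair removes the ring and all three stereocentres together: 8 is achiral and acyclic and already carries both esters in differentiated form, and 9 is a commodity aldehyde that supplies C2, C3, the methyl group and the formyl carbon. The forward reaction is an amine-catalysed oxa-Michael/Michael cascade; it must direct the ambident dienol to O-alkylation, close the ring at C4 and pass the chirality of the catalyst to C2, C3 and C4.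

**8 ⇒ 7.** The enol O–H is traced to its methyl ether (C6–OMe), because the free enol is acidic and chelating and would not survive the palladium coupling that builds the chain. The forward hydrolysis must not isomerise the (E)-acrylate.

**7 ⇒ 3 + 6.** The C4–C5 bond is cut between the β-carbon of an acrylate and the α-carbon of a β-methoxyacrylate (Mizoroki–Heck). The neighbouring option, formylation of a glutaconate with two different esters, cannot distinguish its two α-positions, since the glutaconate anion is delocalised over both. With the Heck cut each ester arrives on its own partner and the C–I bond fixes the regiochemistry.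

**6 ⇒ 5 ⇒ 4 and 3 ⇒ 1.** Acrylate 6 is the acryloyl ester of alcohol 5, which is hydroxytyrosol 4 with both phenols benzylated. Iodide 3 is the α-iodination product of methyl (E)-3-methoxyacrylate 1 through adduct 2. The only selectivity issue is phenol versus alcohol alkylation.

## Roads not taken

**Alternative 1:** The obvious first cut is the acyl–oxygen bond of the arm ester, giving alcohol 5 and ring acid A1 (C3 hydroxymethyl silylated). The dihydropyran of A1 would then come from an inverse-electron-demand hetero-Diels–Alder reaction of a 2-formylalkenoate (O1=C6–C5=C4) with an enol ether (C2=C3). That key step gives a 2-alkoxy acetal such as A2, because the dienophile needs oxygen on the carbon that becomes C2. The target has a methyl group there, so the alkoxy group would have to be exchanged for methyl through an oxocarbenium ion, with a third stereocentre to control. A1 is also a masked δ-hydroxy acid: any carboxyl activation after loss of the silyl group closes the lactone. The chosen plan has the methyl group on C2 from the start, carries the hydroxytyrosol ester through ring formation, and never activates a carboxyl group beside a free alcohol.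

**Alternative 2:** Cut O1–C6 and C5–C6 and read the rest as a δ-lactone. Unsaturated lactone A3 (from methyl (R)-3-hydroxybutanoate by dianion alkylation, reduction, Z-olefination and lactonisation) would take up an acetate enolate at its β-carbon trans to the neighbouring substituent and then a formate ester at the α-carbon, giving formyl lactone A4. Acid methanolysis (acyl-lactone rearrangement) would convert A4 into the dihydropyran ester. Every step has precedent and substrate control is reliable. The stereocentres are, however, bought one at a time with strong bases and several protecting-group changes, in about ten steps, and the acidic methanol of the rearrangement threatens the arm ester by transesterification. The chosen plan reaches the ring one step after the achiral dienol.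

**Alternative 3:** Cut only O1–C2: the open-chain enal–enol A5 would close by intramolecular oxa-Michael addition under thermodynamic control. The ring closure is safe, but A5 must first be assembled with its C4 stereocentre by a separate enantioselective C–C bond formation. It also needs an (E)-ethylidene group installed by aldol condensation with acetaldehyde next to a second, enolised aldehyde. The chosen plan enters the same equilibrium manifold (A5 is the retro-oxa-Michael isomer of 11) in one operation from 8 and 9, and keeps the thermodynamic correction without a separate synthesis of A5.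

Key step: step 6

## Route

**Step 1**  
Reactants: 1 methyl (E)-3-methoxyacrylate  
Product: 3 methyl (Z)-2-iodo-3-methoxyacrylate, via acetoxy iodide adduct 2 (not isolated)  
Conditions: NIS, AcOH, CH2Cl2, rt; then Et3N, rt  
Reagents that add atoms: N-iodosuccinimide, `O=C1CCC(=O)N1I`  
Why: Iodination–elimination of a β-alkoxyacrylate: iodonium attack at the nucleophilic α-carbon and capture of the oxocarbenium ion by acetate give 2, and Et3N removes acetic acid by E1cB elimination to the preferred (Z)-iodide (OMe cis to I).

**Step 2**  
Reactants: 4 hydroxytyrosol [4-(2-hydroxyethyl)benzene-1,2-diol]  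
Product: 5 2-[3,4-bis(benzyloxy)phenyl]ethanol  
Conditions: BnBr (2.1 equiv), K2CO3, acetone, reflux  
Reagents that add atoms: benzyl bromide, `BrCc1ccccc1`  
Why: Williamson etherification; K2CO3 deprotonates only the phenols, so the aliphatic alcohol stays free.

**Step 3**  
Reactants: 5 2-[3,4-bis(benzyloxy)phenyl]ethanol  
Product: 6 2-[3,4-bis(benzyloxy)phenyl]ethyl acrylate  
Conditions: acryloyl chloride, Et3N, CH2Cl2, 0 °C  
Reagents that add atoms: acryloyl chloride, `C=CC(Cl)=O`  
Why: O-acylation of a primary alcohol with an acid chloride; low temperature keeps chloride and amine from adding to the acrylate.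

**Step 4**  
Reactants: 3 methyl (Z)-2-iodo-3-methoxyacrylate; 6 2-[3,4-bis(benzyloxy)phenyl]ethyl acrylate  
Product: 7 1-{2-[3,4-bis(benzyloxy)phenyl]ethyl} 5-methyl (2E,4E)-4-(methoxymethylene)pent-2-enedioate  
Conditions: Pd(OAc)2 (5 mol %), P(o-tolyl)3 (10 mol %), Et3N, MeCN, 70 °C  
Reagents that add atoms: none  
Why: Mizoroki–Heck reaction: the C–I bond of 3 adds to zerovalent palladium with retention, the alkenyl–palladium species inserts the acrylate at its unsubstituted carbon, and syn β-hydride elimination gives the (E)-acrylate; the C4–C5 bond forms with each ester already on its own side.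

**Step 5**  
Reactants: 7 1-{2-[3,4-bis(benzyloxy)phenyl]ethyl} 5-methyl (2E,4E)-4-(methoxymethylene)pent-2-enedioate  
Product: 8 1-{2-[3,4-bis(benzyloxy)phenyl]ethyl} 5-methyl (2E,4Z)-4-(hydroxymethylene)pent-2-enedioate  
Conditions: 2 M aq HCl, THF, rt to 40 °C  
Reagents that add atoms: water, `O`  
Why: Acid hydrolysis of a vinylogous carbonate enol ether (C-protonation, addition of water at C6, loss of methanol); the product is held as the hydrogen-bonded enol, and benzyl ethers and both esters tolerate dilute aqueous acid.

**Step 6**  
Reactants: 8 1-{2-[3,4-bis(benzyloxy)phenyl]ethyl} 5-methyl (2E,4Z)-4-(hydroxymethylene)pent-2-enedioate; 9 (E)-crotonaldehyde [(E)-but-2-enal]  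
Product: 11 methyl (2R,3S,4S)-4-(2-{2-[3,4-bis(benzyloxy)phenyl]ethoxy}-2-oxoethyl)-3-formyl-2-methyl-3,4-dihydro-2H-pyran-5-carboxylate, via oxa-Michael adduct 10 (not isolated)  
Conditions: (S)-α,α-diphenylprolinol trimethylsilyl ether (20 mol %), 9 (4 equiv), toluene, 0 °C to rt  
Reagents that add atoms: none  
Why: Proposed new method: the amine and 9 form an iminium ion, the enol oxygen of 8 adds to its β-carbon (future C2) on the face away from the CPh2(OSiMe3) group (2R), and the enamine of 10 so formed adds through its α-carbon (future C3) to C4, the β-carbon of the acrylate arm, in a 6-exo-trig ring closure; hydrolysis then frees 11 and the catalyst. The closest known reaction type is the oxa-Michael/Michael cascade of enals with 2-hydroxyaryl Michael acceptors (2-(2-nitrovinyl)phenols, 2-hydroxycinnamates) that gives 2,3,4-trisubstituted chromans with this class of catalyst; here the benzo C=C bond is replaced by the enol C6=C5 of a 2-formyl ester, which is a weaker oxygen nucleophile than a phenol but leaves a more electrophilic acceptor at C4 because the oxygen lone pair is drawn into the C5 ester. The enamine is attacked on the face left open by the same shielding group, so O1 and C4 are delivered to one face of the (E)-alkene and methyl and formyl come out trans (3S). C4 is set in a half-chair transition state with a planar dienoate, in which the C2 methyl group and the enamine stay pseudo-equatorial and the acrylate arm ends trans to the formyl group (4S). The step needs O- instead of C-alkylation of the ambident dienol: C5 is fully substituted, so its attack gives only a congested adduct that can revert, whereas the O-adduct is removed by the ring closure. The oxa-Michael addition is reversible and C3 is α to the formyl group, so C2 and C3 of 11 can still equilibrate towards the all-trans isomer relative to the fixed C4, the arrangement with all three substituents pseudo-equatorial.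

**Step 7**  
Reactants: 11 methyl (2R,3S,4S)-4-(2-{2-[3,4-bis(benzyloxy)phenyl]ethoxy}-2-oxoethyl)-3-formyl-2-methyl-3,4-dihydro-2H-pyran-5-carboxylate  
Product: 12 methyl (2R,3R,4S)-4-(2-{2-[3,4-bis(benzyloxy)phenyl]ethoxy}-2-oxoethyl)-3-(hydroxymethyl)-2-methyl-3,4-dihydro-2H-pyran-5-carboxylate  
Conditions: NaBH4, CeCl3·7H2O, MeOH–THF, −40 °C; AcOH quench  
Reagents that add atoms: none  
Why: Luche-type borohydride reduction of an aldehyde beside a saturated ester and a vinylogous carbonate; low temperature and an acidic quench should keep the new alkoxide from lactonising and the β-alkoxy aldehyde from β-elimination; the C3 descriptor changes from S to R only through CIP priorities.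

**Step 8**  
Reactants: 12 methyl (2R,3R,4S)-4-(2-{2-[3,4-bis(benzyloxy)phenyl]ethoxy}-2-oxoethyl)-3-(hydroxymethyl)-2-methyl-3,4-dihydro-2H-pyran-5-carboxylate  
Product: 13 methyl (2R,3R,4S)-4-{2-[2-(3,4-dihydroxyphenyl)ethoxy]-2-oxoethyl}-3-(hydroxymethyl)-2-methyl-3,4-dihydro-2H-pyran-5-carboxylate  
Conditions: H2 (1 atm), 10% Pd/C, EtOAc, rt  
Reagents that add atoms: none  
Why: Hydrogenolysis of the two aryl benzyl ethers under neutral conditions; the C5=C6 bond is a trisubstituted donor–acceptor alkene that is slow to hydrogenate, and no acid or base is present to close the lactone.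

## Compound list

```
1 | methyl (E)-3-methoxyacrylate | CO/C=C/C(=O)OC | starting material
2 | methyl 3-acetoxy-2-iodo-3-methoxypropanoate (diastereomer mixture) | COC(OC(C)=O)C(I)C(=O)OC | intermediate (not isolated)
3 | methyl (Z)-2-iodo-3-methoxyacrylate | CO/C=C(\I)C(=O)OC | intermediate
4 | hydroxytyrosol, 4-(2-hydroxyethyl)benzene-1,2-diol | OCCc1ccc(O)c(O)c1 | starting material
5 | 2-[3,4-bis(benzyloxy)phenyl]ethanol | OCCc1ccc(OCc2ccccc2)c(OCc2ccccc2)c1 | intermediate
6 | 2-[3,4-bis(benzyloxy)phenyl]ethyl acrylate | C=CC(=O)OCCc1ccc(OCc2ccccc2)c(OCc2ccccc2)c1 | intermediate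
7 | 1-{2-[3,4-bis(benzyloxy)phenyl]ethyl} 5-methyl (2E,4E)-4-(methoxymethylene)pent-2-enedioate | CO/C=C(\C=C\C(=O)OCCc1ccc(OCc2ccccc2)c(OCc2ccccc2)c1)C(=O)OC | intermediate
8 | 1-{2-[3,4-bis(benzyloxy)phenyl]ethyl} 5-methyl (2E,4Z)-4-(hydroxymethylene)pent-2-enedioate | O/C=C(/C=C/C(=O)OCCc1ccc(OCc2ccccc2)c(OCc2ccccc2)c1)C(=O)OC | intermediate
9 | (E)-crotonaldehyde, (E)-but-2-enal | C/C=C/C=O | starting material
10 | 1-{2-[3,4-bis(benzyloxy)phenyl]ethyl} 5-methyl (2E,4E)-4-({[(2R)-4-oxobutan-2-yl]oxy}methylene)pent-2-enedioate (present as its enamine) | O=CC[C@@H](C)O/C=C(\C=C\C(=O)OCCc1ccc(OCc2ccccc2)c(OCc2ccccc2)c1)C(=O)OC | intermediate (not isolated)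
11 | methyl (2R,3S,4S)-4-(2-{2-[3,4-bis(benzyloxy)phenyl]ethoxy}-2-oxoethyl)-3-formyl-2-methyl-3,4-dihydro-2H-pyran-5-carboxylate | COC(=O)C1=CO[C@H](C)[C@@H](C=O)[C@@H]1CC(=O)OCCc1ccc(OCc2ccccc2)c(OCc2ccccc2)c1 | intermediate
12 | methyl (2R,3R,4S)-4-(2-{2-[3,4-bis(benzyloxy)phenyl]ethoxy}-2-oxoethyl)-3-(hydroxymethyl)-2-methyl-3,4-dihydro-2H-pyran-5-carboxylate | COC(=O)C1=CO[C@H](C)[C@@H](CO)[C@@H]1CC(=O)OCCc1ccc(OCc2ccccc2)c(OCc2ccccc2)c1 | intermediate
13 | methyl (2R,3R,4S)-4-{2-[2-(3,4-dihydroxyphenyl)ethoxy]-2-oxoethyl}-3-(hydroxymethyl)-2-methyl-3,4-dihydro-2H-pyran-5-carboxylate | COC(=O)C1=CO[C@H](C)[C@@H](CO)[C@@H]1CC(=O)OCCc1ccc(O)c(O)c1 | target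
```

## Step count and risk

Total step count: 8. Longest linear sequence: 7 steps (4 → 5 → 6 → 7 → 8 → 11 → 12 → 13); step 1 is a one-step branch.

**Step 6 (key step, proposed new method).**
- The dienol may alkylate the iminium ion through carbon (vinylogously, at the acrylate α-carbon) instead of oxygen, or the amine may condense with the formyl tautomer of 8 to a vinylogous carbamate and be withdrawn.
- Because 8 is a better leaving group than a phenol, the stationary concentration of adduct 10 may be low, so self-condensation of 9 through its dienamine can compete with ring closure.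
- Facial selectivity at C4 rests on a half-chair model; if it is imperfect, it appears as loss of enantiomeric purity once C2 and C3 have equilibrated.
- If the sense of induction is opposite to the shielding model, the (R)-catalyst is used.

Fallback, known reaction types only, from 7 to 11: 7 is heated with commercial (R)-pent-4-en-2-ol and catalytic PPTS in toluene with removal of methanol. This acid-catalysed alkoxy exchange at C6, with retention at the carbinol carbon, gives the homoallyl enol ether F1. Oxidative cleavage of its terminal alkene (OsO4 cat., NaIO4, 2,6-lutidine, dioxane–water; the electron-poor conjugated C=C bonds react far more slowly) gives aldehyde 10 as an isolated, configurationally defined compound. 10 is closed to 11 by amine-catalysed intramolecular Michael addition of an aldehyde to an enoate, with the same (S)-prolinol ether, so that the preset 2R centre and the catalyst act in the same sense. The O1–C2 bond and the C2 configuration then come from a purchased alcohol, no free dienol meets the amine at the start, and ring closure is intramolecular from the outset. The fallback does not remove the enamine Michael closure itself.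

**Step 5.** The vinylogous carbonate may hydrolyse slowly. Under forcing acid the acrylate can isomerise through the formyl tautomer, and the enol oxygen can then close onto the arm ester with expulsion of 5. Fallback, from 7 to 8: 7 is treated with pyrrolidine in MeOH at rt (addition–elimination at C6) to give enaminoester F2. Its vinylogous carbamate is C-protonated far more easily than the enol ether and is hydrolysed with dilute aqueous HCl in THF at 0 °C to rt, giving 8 without warming.

**Step 7.** The alkoxide or alkoxyborate formed at C3–CH2O may transesterify intramolecularly onto the arm ester (δ-lactone closure with loss of 5); base-induced β-elimination of O1 before reduction is the second risk. Fallback, from 11 to 12: lactonisation is made the route. Reduction followed by catalytic DBU converts 11 into bicyclic lactone F3 and alcohol 5. F3 is opened with LiOH (1 equiv, THF–water, 0 °C; the vinylogous carbonate ester is far less electrophilic) to lithium carboxylate F4. F4 is O-alkylated in DMF with bromide F5 (from the recovered 5, CBr4/PPh3) to give 12, with no carboxyl group ever activated beside the free alcohol.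

**Step 4.** Insertion of the α-carbonyl alkenyl–palladium species may be sluggish, with reductive loss of iodine from 3 or a second arylation-type insertion on the product diene. Fallback, from 5 (with 3) to 7: 5 is esterified with propiolic acid (DCC, CH2Cl2, −20 °C) to propiolate F6. Copper-catalysed β-borylation (B2pin2, CuCl, Xantphos, NaOtBu, MeOH, THF; syn addition) gives (E)-boryl acrylate F7. Suzuki–Miyaura coupling of F7 with 3 (PdCl2(dppf), K3PO4, dioxane–water) gives 7 with both alkene geometries defined by the partners.

**Step 8.** Partial saturation of the C5=C6 bond or stalled hydrogenolysis is possible, and prolonged reaction invites lactonisation. Fallback, from 12 to 13: non-reductive debenzylation with BCl3 and pentamethylbenzene (CH2Cl2, −78 °C), a Lewis-acid cleavage in which the benzyl cation is trapped by the arene; no new compound is made.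

## Further compounds

```
F1 | step 6 | 1-{2-[3,4-bis(benzyloxy)phenyl]ethyl} 5-methyl (2E,4E)-4-({[(2R)-pent-4-en-2-yl]oxy}methylene)pent-2-enedioate | C=CC[C@@H](C)O/C=C(\C=C\C(=O)OCCc1ccc(OCc2ccccc2)c(OCc2ccccc2)c1)C(=O)OC
F2 | step 5 | 1-{2-[3,4-bis(benzyloxy)phenyl]ethyl} 5-methyl (2E,4E)-4-(pyrrolidin-1-ylmethylene)pent-2-enedioate | C1CCCN1/C=C(\C=C\C(=O)OCCc1ccc(OCc2ccccc2)c(OCc2ccccc2)c1)C(=O)OC
F3 | step 7 | methyl (4aS,8R,8aR)-8-methyl-3-oxo-1,3,4,4a,8,8a-hexahydropyrano[3,4-c]pyran-5-carboxylate | COC(=O)C1=CO[C@H](C)[C@H]2COC(=O)C[C@H]12
F4 | step 7 | lithium 2-[(2R,3R,4S)-3-(hydroxymethyl)-5-(methoxycarbonyl)-2-methyl-3,4-dihydro-2H-pyran-4-yl]acetate | [Li+].COC(=O)C1=CO[C@H](C)[C@@H](CO)[C@@H]1CC(=O)[O-]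
F5 | step 7 | 1,2-bis(benzyloxy)-4-(2-bromoethyl)benzene | BrCCc1ccc(OCc2ccccc2)c(OCc2ccccc2)c1
F6 | step 4 | 2-[3,4-bis(benzyloxy)phenyl]ethyl prop-2-ynoate | C#CC(=O)OCCc1ccc(OCc2ccccc2)c(OCc2ccccc2)c1
F7 | step 4 | 2-[3,4-bis(benzyloxy)phenyl]ethyl (E)-3-(4,4,5,5-tetramethyl-1,3,2-dioxaborolan-2-yl)acrylate | CC1(C)OB(/C=C/C(=O)OCCc2ccc(OCc3ccccc3)c(OCc3ccccc3)c2)OC1(C)C
F0 | step 8 | none | none
A1 | alternative 1 | 2-[(2R,3R,4S)-3-{[(tert-butyldimethylsilyl)oxy]methyl}-5-(methoxycarbonyl)-2-methyl-3,4-dihydro-2H-pyran-4-yl]acetic acid | COC(=O)C1=CO[C@H](C)[C@@H](CO[Si](C)(C)C(C)(C)C)[C@@H]1CC(=O)O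
A2 | alternative 1 | methyl (2R,3R,4S)-3-{[(tert-butyldimethylsilyl)oxy]methyl}-2-ethoxy-4-(2-methoxy-2-oxoethyl)-3,4-dihydro-2H-pyran-5-carboxylate | COC(=O)C1=CO[C@@H](OCC)[C@@H](CO[Si](C)(C)C(C)(C)C)[C@@H]1CC(=O)OC
A3 | alternative 2 | (5R,6R)-5-[(benzyloxy)methyl]-6-methyl-5,6-dihydro-2H-pyran-2-one | O=C1O[C@H](C)[C@@H](COCc2ccccc2)C=C1
A4 | alternative 2 | 2-[3,4-bis(benzyloxy)phenyl]ethyl 2-[(4S,5R,6R)-5-[(benzyloxy)methyl]-3-(hydroxymethylene)-6-methyl-2-oxotetrahydro-2H-pyran-4-yl]acetate | O=C1O[C@H](C)[C@@H](COCc2ccccc2)[C@H](CC(=O)OCCc2ccc(OCc3ccccc3)c(OCc3ccccc3)c2)C1=CO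
A5 | alternative 3 | 1-{2-[3,4-bis(benzyloxy)phenyl]ethyl} 5-methyl (3S)-4-(hydroxymethylene)-3-[(2E)-1-oxobut-2-en-2-yl]pentanedioate | C/C=C(/C=O)[C@@H](C(=CO)C(=O)OC)CC(=O)OCCc1ccc(OCc2ccccc2)c(OCc2ccccc2)c1
```
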